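**Retrosynthetic overview**

- The last bond made is the aryl ester C–O between the C4 phenol oxygen and (S)-3-acetoxybutanoyl chloride. The only stereocentre is bought with (S)-3-hydroxybutanoic acid.
- The (E)-cinnamate C=C comes from a Wittig olefination of the benzaldehyde, which is reached by reduction and oxidation of a ring ester.
- The strategy rests on the single benzene ring and its 1,3,4 pattern: carbon substituent on C1, prenyl CH2 on C3, oxygen on C4. The ring bonds C2–C3 and C4–C5 are cut. C1, C2, C5 and C6 (with the C1 ester carbon) come from methyl coumalate (pyrone C5, C6, C3, C4); C3 and C4 are the two alkyne carbons of a triisopropylsilyl ynol ether; the pyrone O–C(=O) bridge leaves as CO2.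
- The ynol ether comes from methyl 4-methylpent-3-enoate by one-carbon ester-to-ynolate homologation and O-silylation.
- Ring order: there is one ring and it is formed in the cycloaddition; all other steps adjust side chains.

Key step: step 3

Remark: the acetoxy-bearing carbon is S as drawn; no step makes or breaks a bond at it. ortho-Prenyl phenols cyclise to chromans under acid, so every step after ring formation is run neutral or buffered.

**Route**

Step 1
Reactants: 1 4-methylpent-3-enoic acid
Product: 2 methyl 4-methylpent-3-enoate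
Conditions: MeI, K2CO3, DMF, rt
Reagents that add atoms: iodomethane, CI
Why: SN2 O-alkylation of the carboxylate esterifies without acid, which would otherwise lactonise this β,γ-unsaturated acid through the tertiary cation.

Step 2
Reactants: 2 methyl 4-methylpent-3-enoate
Product: 5 triisopropyl[(5-methylhex-4-en-1-yn-1-yl)oxy]silane, via lithium dibromoenolate 3 (not isolated), via lithium ynolate 4 (not isolated)
Conditions: CH2Br2, lithium 2,2,6,6-tetramethylpiperidide, THF, −78 °C; LiN(SiMe3)2; n-BuLi, −78 → 0 °C; iPr3SiCl, −78 → 0 °C; chromatography on Et3N-washed silica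
Reagents that add atoms: dibromomethane, BrCBr; chlorotriisopropylsilane, CC(C)[Si](Cl)(C(C)C)C(C)C
Why: Kowalski ester homologation, in which LiCHBr2 adds to the ester, the dibromoketone enolate 3 undergoes Br/Li exchange and the carbenoid rearranges by 1,2-shift of the prenyl CH2 to ynolate 4, which the bulky silyl chloride should trap on oxygen (ynol silyl ether synthesis).

Step 3
Reactants: 5 triisopropyl[(5-methylhex-4-en-1-yn-1-yl)oxy]silane; 6 methyl coumalate (methyl 2-oxo-2H-pyran-5-carboxylate)
Product: 8 methyl 3-(3-methylbut-2-en-1-yl)-4-[(triisopropylsilyl)oxy]benzoate, via bicyclic lactone adduct 7 (not isolated)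
Conditions: 5 (1.3 equiv), PhMe, 110 °C, sealed tube, Ar
Reagents that add atoms: none
Why: Inverse-electron-demand [4+2] cycloaddition, in which the electron-rich ynol silyl ether adds across C3 and C6 of the electron-poor 2-pyrone diene, probably asynchronously: the alkyne carbon β to oxygen (bearing the prenyl CH2) bonds first to pyrone C6 and the silyloxy-bearing carbon then closes onto C3. The closest known reaction type is the cycloaddition of methyl coumalate with ynamines, alkoxyalkynes, enol ethers and ketene acetals followed by CO2 extrusion to para-heteroatom-substituted benzoates. The six-membered carbocycle is closed by this intermolecular [4+2] event, which forms two ring C–C bonds and gives the 2-oxabicyclo[2.2.2]octadienone 7; retro-[4+2] loss of CO2 from 7 at the same temperature turns it into the benzene ring. No stereocentre is created, since the two bridgehead centres of 7 vanish on aromatisation. The step needs regioselectivity, which the match of the most electrophilic pyrone carbon (C6, terminus of the dienoate and β to the 5-ester) with the nucleophilic alkyne carbon should secure, placing silyloxy para and prenyl meta to the ester; it also needs chemoselectivity, secured because the trisubstituted prenyl olefin is a far poorer dienophile than the ynol ether and the bulky iPr3Si group slows the 1,3-silyl shift to a silylketene.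

Step 4
Reactants: 8 methyl 3-(3-methylbut-2-en-1-yl)-4-[(triisopropylsilyl)oxy]benzoate
Product: 9 {3-(3-methylbut-2-en-1-yl)-4-[(triisopropylsilyl)oxy]phenyl}methanol
Conditions: iBu2AlH (2.5 equiv), CH2Cl2, −78 → 0 °C; aq. potassium sodium tartrate (KNaC4H4O6) work-up
Reagents that add atoms: none
Why: Hydride reduction of the aryl ester to the benzylic alcohol with iBu2AlH, which leaves the aryl silyl ether and the isolated olefin untouched.

Step 5
Reactants: 9 {3-(3-methylbut-2-en-1-yl)-4-[(triisopropylsilyl)oxy]phenyl}methanol; 10 methyl (triphenylphosphoranylidene)acetate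
Product: 12 methyl (E)-3-{3-(3-methylbut-2-en-1-yl)-4-[(triisopropylsilyl)oxy]phenyl}prop-2-enoate, via aryl aldehyde 11 (not isolated)
Conditions: MnO2 (10 equiv), 10 (1.3 equiv), CH2Cl2, rt → 40 °C
Reagents that add atoms: none
Why: Tandem benzylic oxidation with MnO2 and Wittig olefination, in which aldehyde 11 is trapped as it forms by the stabilised ylide, which should give the E-alkene.

Step 6
Reactants: 12 methyl (E)-3-{3-(3-methylbut-2-en-1-yl)-4-[(triisopropylsilyl)oxy]phenyl}prop-2-enoate
Product: 13 methyl (E)-3-[4-hydroxy-3-(3-methylbut-2-en-1-yl)phenyl]prop-2-enoate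
Conditions: Bu4NF (1.1 equiv), AcOH (1.1 equiv), THF, 0 °C
Reagents that add atoms: none
Why: Fluoride-induced cleavage of the aryl silyl ether, with acetic acid buffering the phenoxide so that the methyl enoate is neither hydrolysed nor attacked in a conjugate sense.

Step 7
Reactants: 14 (S)-3-hydroxybutanoic acid
Product: 15 (S)-3-acetoxybutanoic acid
Conditions: AcCl (3 equiv, neat), 0 °C → rt; evaporate
Reagents that add atoms: acetyl chloride, CC(=O)Cl
Why: O-Acetylation of the secondary alcohol by acyl chloride; the C–O bond at the stereocentre is not broken, so the S configuration is retained.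

Step 8
Reactants: 15 (S)-3-acetoxybutanoic acid
Product: 16 (S)-3-acetoxybutanoyl chloride
Conditions: (COCl)2, cat. DMF, CH2Cl2, 0 °C → rt; evaporate, use at once
Reagents that add atoms: oxalyl chloride, O=C(Cl)C(Cl)=O
Why: Acid chloride formation through the Vilsmeier-type chloroiminium species proceeds at room temperature without base, so the β-acetoxy group is not eliminated.

Step 9
Reactants: 13 methyl (E)-3-[4-hydroxy-3-(3-methylbut-2-en-1-yl)phenyl]prop-2-enoate; 16 (S)-3-acetoxybutanoyl chloride
Product: 17 methyl (E)-3-{4-[(S)-3-acetoxybutanoyloxy]-3-(3-methylbut-2-en-1-yl)phenyl}prop-2-enoate (CNP0290147.1)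
Conditions: pyridine (2 equiv), CH2Cl2, −40 → 0 °C
Reagents that add atoms: none
Why: Pyridine-mediated acylation of the phenol (nucleophilic acyl substitution through the acylpyridinium ion), where the weak base and low temperature should suppress E1cB loss of acetate and pyridine scavenges the HCl that would cyclise the ortho-prenyl phenol; the stereocentre is β to the carbonyl and cannot epimerise.

**Compound list**

1 | 4-methylpent-3-enoic acid | CC(C)=CCC(=O)O | starting material
2 | methyl 4-methylpent-3-enoate | COC(=O)CC=C(C)C | intermediate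
3 | lithium 1,1-dibromo-5-methylhexa-1,4-dien-2-olate | [Li+].[O-]C(CC=C(C)C)=C(Br)Br | intermediate
4 | lithium 5-methylhex-4-en-1-yn-1-olate | [Li+].[O-]C#CCC=C(C)C | intermediate
5 | triisopropyl[(5-methylhex-4-en-1-yn-1-yl)oxy]silane | CC(C)=CCC#CO[Si](C(C)C)(C(C)C)C(C)C | intermediate
6 | methyl coumalate (methyl 2-oxo-2H-pyran-5-carboxylate) | COC(=O)C1=COC(=O)C=C1 | starting material
7 | methyl 7-(3-methylbut-2-en-1-yl)-3-oxo-8-[(triisopropylsilyl)oxy]-2-oxabicyclo[2.2.2]octa-5,7-diene-6-carboxylate (racemic) | O=C1OC2C(CC=C(C)C)=C(O[Si](C(C)C)(C(C)C)C(C)C)C1C=C2C(=O)OC | intermediate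
8 | methyl 3-(3-methylbut-2-en-1-yl)-4-[(triisopropylsilyl)oxy]benzoate | COC(=O)c1ccc(O[Si](C(C)C)(C(C)C)C(C)C)c(CC=C(C)C)c1 | intermediate
9 | {3-(3-methylbut-2-en-1-yl)-4-[(triisopropylsilyl)oxy]phenyl}methanol | OCc1ccc(O[Si](C(C)C)(C(C)C)C(C)C)c(CC=C(C)C)c1 | intermediate
10 | methyl (triphenylphosphoranylidene)acetate | COC(=O)C=P(c1ccccc1)(c1ccccc1)c1ccccc1 | starting material
11 | 3-(3-methylbut-2-en-1-yl)-4-[(triisopropylsilyl)oxy]benzaldehyde | O=Cc1ccc(O[Si](C(C)C)(C(C)C)C(C)C)c(CC=C(C)C)c1 | intermediate
12 | methyl (E)-3-{3-(3-methylbut-2-en-1-yl)-4-[(triisopropylsilyl)oxy]phenyl}prop-2-enoate | COC(=O)/C=C/c1ccc(O[Si](C(C)C)(C(C)C)C(C)C)c(CC=C(C)C)c1 | intermediate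
13 | methyl (E)-3-[4-hydroxy-3-(3-methylbut-2-en-1-yl)phenyl]prop-2-enoate | COC(=O)/C=C/c1ccc(O)c(CC=C(C)C)c1 | intermediate
14 | (S)-3-hydroxybutanoic acid | C[C@H](O)CC(=O)O | starting material
15 | (S)-3-acetoxybutanoic acid | C[C@H](OC(C)=O)CC(=O)O | intermediate
16 | (S)-3-acetoxybutanoyl chloride | C[C@H](OC(C)=O)CC(=O)Cl | intermediate
17 | methyl (E)-3-{4-[(S)-3-acetoxybutanoyloxy]-3-(3-methylbut-2-en-1-yl)phenyl}prop-2-enoate | COC(=O)/C=C/c1ccc(OC(=O)C[C@H](C)OC(C)=O)c(CC=C(C)C)c1 | target

**Step count and risks**

Total steps: 9. Longest linear sequence: 7 (steps 1, 2, 3, 4, 5, 6, 9); steps 7 and 8 form the side branch.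

Steps most likely to fail:

1. Step 3. The cycloaddition may be slower than thermal decay of the ynol ether (silyl shift to a silylketene, oligomerisation), or regiocontrol may erode. The fallback keeps the pyrone but changes the two-carbon partner to a ketene acetal. It sets out from methyl coumalate 6 and comes back at benzoate 8. Purchased 5-methylhex-4-enoic acid F1 is doubly deprotonated with LiN(iPr)2 (2.2 equiv) and silylated with Me3SiCl in THF at −78 °C to the ketene bis(trimethylsilyl) acetal F2. Heating F2 with 6 in toluene or xylene should give, by the known coumalate/ketene acetal cycloaddition with the same regiochemistry, the bridged lactone F3. F3 loses CO2 to the dihydroarene F4, and F4 aromatises by loss of trimethylsilanol to the aryl trimethylsilyl ether F5. KF in aqueous MeOH then frees methyl 4-hydroxy-3-(3-methylbut-2-en-1-yl)benzoate F6, and iPr3SiCl with imidazole in DMF should give 8.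

2. Step 2. The β,γ-unsaturated ester may be deprotonated at its α-carbon instead of adding LiCHBr2; the skipped enyne may be isomerised into conjugation by residual lithium amide; silylation may occur on carbon. The fallback reaches the ynolate by oxidation of an acetylide instead of by carbenoid rearrangement. It sets out from ester 2 and comes back at ynolate 4, and so at 5. Ester 2 is reduced with iBu2AlH (1.05 equiv, CH2Cl2, −78 °C) to 4-methylpent-3-enal F7. F7 is homologated with the Ohira–Bestmann reagent (dimethyl (1-diazo-2-oxopropyl)phosphonate, K2CO3, MeOH, 0 °C) to 5-methylhex-4-en-1-yne F8. Deprotonation with n-BuLi in THF at −78 °C gives the lithium acetylide F9, and oxidation with LiOOtBu (from tBuOOH and LiN(SiMe3)2, −78 → 0 °C) should give ynolate 4, which is silylated as in step 2.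

3. Step 9. Base-induced β-elimination of acetate through the activated acyl species would give the crotonate, and unscavenged HCl would cyclise the prenyl phenol. The fallback puts the acetate on last. It sets out from hydroxy acid 14 and phenol 13 and comes back at target 17. Acid 14 is silylated with tBuMe2SiCl and imidazole in DMF to the bis-silyl derivative F10, and K2CO3 in aqueous MeOH cleaves the silyl ester to (S)-3-(tert-butyldimethylsilyloxy)butanoic acid F11. F11 is coupled with 13 by EDC·HCl and catalytic DMAP in CH2Cl2 to the silyloxy aryl ester F12, whose silyloxy group is a poor leaving group. HF·pyridine in THF at 0 °C should give the β-hydroxy aryl ester F13, and Ac2O with pyridine at 0 °C should give 17.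

Further compounds
F1 | step 3 | 5-methylhex-4-enoic acid | CC(C)=CCCC(=O)O
F2 | step 3 | [(5-methylhexa-1,4-diene-1,1-diyl)bis(oxy)]bis(trimethylsilane) | CC(C)=CCC=C(O[Si](C)(C)C)O[Si](C)(C)C
F3 | step 3 | methyl 7-(3-methylbut-2-en-1-yl)-3-oxo-8,8-bis[(trimethylsilyl)oxy]-2-oxabicyclo[2.2.2]oct-5-ene-6-carboxylate | O=C1OC2C(CC=C(C)C)C(O[Si](C)(C)C)(O[Si](C)(C)C)C1C=C2C(=O)OC
F4 | step 3 | methyl 3-(3-methylbut-2-en-1-yl)-4,4-bis[(trimethylsilyl)oxy]cyclohexa-1,5-diene-1-carboxylate | COC(=O)C1=CC(CC=C(C)C)C(O[Si](C)(C)C)(O[Si](C)(C)C)C=C1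
F5 | step 3 | methyl 3-(3-methylbut-2-en-1-yl)-4-[(trimethylsilyl)oxy]benzoate | COC(=O)c1ccc(O[Si](C)(C)C)c(CC=C(C)C)c1
F6 | step 3 | methyl 4-hydroxy-3-(3-methylbut-2-en-1-yl)benzoate | COC(=O)c1ccc(O)c(CC=C(C)C)c1
F7 | step 2 | 4-methylpent-3-enal | CC(C)=CCC=O
F8 | step 2 | 5-methylhex-4-en-1-yne | CC(C)=CCC#C
F9 | step 2 | (5-methylhex-4-en-1-yn-1-yl)lithium | [Li]C#CCC=C(C)C
F10 | step 9 | tert-butyldimethylsilyl (S)-3-[(tert-butyldimethylsilyl)oxy]butanoate | C[C@H](O[Si](C)(C)C(C)(C)C)CC(=O)O[Si](C)(C)C(C)(C)C
F11 | step 9 | (S)-3-[(tert-butyldimethylsilyl)oxy]butanoic acid | C[C@H](O[Si](C)(C)C(C)(C)C)CC(=O)O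
F12 | step 9 | methyl (E)-3-{4-[(S)-3-(tert-butyldimethylsilyloxy)butanoyloxy]-3-(3-methylbut-2-en-1-yl)phenyl}prop-2-enoate | COC(=O)/C=C/c1ccc(OC(=O)C[C@H](C)O[Si](C)(C)C(C)(C)C)c(CC=C(C)C)c1
F13 | step 9 | methyl (E)-3-{4-[(S)-3-hydroxybutanoyloxy]-3-(3-methylbut-2-en-1-yl)phenyl}prop-2-enoate | COC(=O)/C=C/c1ccc(OC(=O)C[C@H](C)O)c(CC=C(C)C)c1
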